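All constants belong to no real substance; what happens was integrated by code.

Slowness comes first here: alone, the uncatalysed step halves substrate every 7.87 s, and uncatalysed product is the substrate that this first-order loss takes before the enzyme step does.

| setting | ash | alder | birch | oak |
|---|---|---|---|---|
| substrate | 5.0 mM (fed, over 64.0 s) | 5.0 mM | 5.0 mM | 5.0 mM |
| enzyme | 0.50 µM | 0.50 µM | 0.50 µM | 0.50 µM |
| time | 80 s |  | 80 s |  |
| remark | all but substrate at the start; substrate goes in evenly over 64.0 s, the run ends at 80 s | a single well-mixed tank run continuously and read at steady state, 240 s in it on average | everything together in a closed stirred flask, run for 80 s | a single well-mixed tank run continuously and read at steady state, 80 s in it on average |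

    substrate + enzyme → target + enzyme, rate k1*[substrate]^1.5*[enzyme]/(1 + ([substrate]/Kh1)^1.5) (Kh1 = 10.1 mM, k1 = 7.36 × 10⁷ /M^1.5/s)
    substrate → uncatalysed product (k2 = 0.0881 /s)

1. the set-up with the highest share of target in all that became target or uncatalysed product, at the outlet or at the end ("none" if the first two lie within 2 percentage points) (ash / alder / birch / oak / none)
2. share of target in all that became target or uncatalysed product, at the outlet or at the end, ash
3. share of target in all that became target or uncatalysed product, at the outlet or at the end, alder
4. share of target in all that became target or uncatalysed product, at the outlet or at the end, birch
5. share of target in all that became target or uncatalysed product, at the outlet or at the end, oak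

- the stated concentrations are those of everything mixed, before any reaction; amounts are the same in each set-up
- the feed brings no volume worth counting
- run time (ash): 80 s

I solve the two ends and join them. Leaving aside crowding, the denominator of the enzyme rate, the rate of the enzyme step over that of the uncatalysed step grows as the square root of s, the substrate concentration. The ratio is one at 0.00573 mM, the square of the uncatalysed rate constant over the enzyme rate constant times the enzyme concentration. I call this the break-even concentration s*. With x the square root of s/s*, the momentary share of target (the selectivity) is x over one plus x.

In birch, x starts at 29.5, and crowding lowers the rate ratio to 21.9, so s first falls at 10.1 mM/s. Without crowding, s crosses s* at the knee, 15.0 s, and 80 s lies 8.26 half-lives of the uncatalysed step beyond it. In this crowding-free reckoning, uncatalysed product levels off at twice s* multiplied by the difference between x at the start and the logarithm of one plus that x, which is 0.299 mM. That gives target a share of 94.0 %.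

A tank with mean residence time τ holds s at one level, and while its feed lasts ash roughly does too, with the dosing time as its τ. Taking N as the charge over the uncatalysed rate constant times τ times s*, x is close to the cube root of N less a third. This gives x of 3.12 for alder, 4.65 for oak and 5.04 for ash during its feed, so shares of 75.7 %, 82.3 % and 83.4 %. I put birch highest.

The forecast, holding that “high substrate favours target”, names birch and gives 83.2 % for ash, 75.8 % for alder, 93.5 % for birch and 82.2 % for oak. The simulation gives birch as best, with 83.1 % for ash, 75.8 % for alder, 93.5 % for birch and 82.2 % for oak, so my crowding-free birch figure stands 0.50 percentage points above its result.

A neighbour of birch holds 2.0 × 10⁻⁴ mM of enzyme, with the rest of its recipe unchanged. Its s* is 0.0358 mM, and x starts at 11.8. The same crowding-free formula as for birch gives 0.664 mM of uncatalysed product, which is 13.3 % of the charge. The simulated neighbour ends with 0 % of its substrate left, uncatalysed product at 14.4 % of the charge, and a share of target of 85.6 %.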